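**Retrosynthetic overview**
- Leachianone A comes from its tris-MOM ether by acetal cleavage. Ring C is the only ring made and is closed last, at the C3–C4 bond, by an enantioselective rhodium-catalysed intramolecular hydroacylation that also sets C2 (S).
- Enabling feature: C3 is an unsubstituted CH2 between the C4 carbonyl (on C4a of ring A) and C2, which carries O1 (on C8a, ortho to C4a) and ring B. C3–C4 plus C2–H therefore map onto addition of a C4 formyl C–H across a C2=C3 1-arylvinyl ether hung on O1, an alkene with no allylic hydrogen.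
- The vinyl ether comes from Tebbe methylenation (C3 enters as the CH2) of the O1 aryl ester of the ring B acid; C4 is carried through this step as CH2OTBS.
- The C8–CH2 bond comes from Negishi coupling of (S)-lavandulylzinc iodide (Evans deconjugative prenylation, reduction, iodination) with a C8 aryl iodide.
- Ring A comes from 2,4,6-trihydroxybenzaldehyde and ring B from 4-hydroxy-2-methoxybenzaldehyde; both are bought aromatic.

Key step: step 16

Remark: MOM = methoxymethyl, TBS = tert-butyldimethylsilyl; "lavandulyl" = 5-methyl-2-(prop-1-en-2-yl)hex-4-en-1-yl.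
Remark: the side-chain centre of the target has the spatial arrangement of (S)-lavandulol; its descriptor becomes R once CH2OH is replaced by CH2–aryl, because the isopropenyl carbon then outranks the benzylic carbon.
Remark: the DTBM-SEGPHOS enantiomer is chosen to deliver hydride to the C2 face that gives 2S; the sense is to be checked on the lavandulyl-free aldehyde.

**Step 1**
Reactants: 1 (S)-4-benzyloxazolidin-2-one; 2 3-methylbut-2-enoyl chloride
Product: 4 (S)-4-benzyl-3-(3-methylbut-2-enoyl)oxazolidin-2-one, via lithium oxazolidinide 3 (not isolated)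
Conditions: n-BuLi, THF, −78 °C; then 2, −78 → 0 °C
Reagents that add atoms: none
Why: N-acylation of the lithiated Evans oxazolidinone by the acid chloride is standard, and the low temperature without amine base avoids deconjugation through the vinylketene.

**Step 2**
Reactants: 4 (S)-4-benzyl-3-(3-methylbut-2-enoyl)oxazolidin-2-one; 5 prenyl bromide (1-bromo-3-methylbut-2-ene)
Product: 7 (S)-4-benzyl-3-[(2S)-5-methyl-2-(prop-1-en-2-yl)hex-4-enoyl]oxazolidin-2-one, via sodium dienolate 6 (not isolated)
Conditions: NaN(SiMe3)2 (1.05 equiv.), THF, −78 °C; then 5, −78 → −40 °C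
Reagents that add atoms: none
Why: Evans asymmetric alkylation in its deconjugative form: γ-deprotonation gives the chelated Z(O)-dienolate, which should be alkylated at the α-carbon on the face opposite the benzyl group, setting the side-chain centre (S here) and moving the alkene into the isopropenyl position.

**Step 3**
Reactants: 7 (S)-4-benzyl-3-[(2S)-5-methyl-2-(prop-1-en-2-yl)hex-4-enoyl]oxazolidin-2-one
Product: 8 (S)-lavandulol [(2S)-5-methyl-2-(prop-1-en-2-yl)hex-4-en-1-ol]
Conditions: LiBH4, H2O (1 equiv.), Et2O, 0 °C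
Reagents that add atoms: none
Why: Reductive cleavage of the N-acyl oxazolidinone by borohydride at the exocyclic carbonyl should release the primary alcohol under non-basic conditions that leave the α-centre and both alkenes untouched and return the auxiliary.

**Step 4**
Reactants: 8 (S)-lavandulol
Product: 9 (S)-lavandulyl iodide [(2S)-1-iodo-5-methyl-2-(prop-1-en-2-yl)hex-4-ene]
Conditions: I2, PPh3, imidazole, CH2Cl2, 0 °C → rt, dark
Reagents that add atoms: iodine, [I][I]
Why: Appel-type iodination proceeds by SN2 displacement at the primary carbon, so the adjacent stereocentre is not involved.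

**Step 5**
Reactants: 10 4-hydroxy-2-methoxybenzaldehyde
Product: 11 2-methoxy-4-(methoxymethoxy)benzaldehyde
Conditions: MOMCl, i-Pr2NEt, CH2Cl2, 0 °C → rt
Reagents that add atoms: chloromethyl methyl ether (MOMCl), COCCl
Why: Williamson-type O-alkylation of the only phenol with the reactive α-chloro ether.

**Step 6**
Reactants: 11 2-methoxy-4-(methoxymethoxy)benzaldehyde
Product: 12 2-methoxy-4-(methoxymethoxy)benzoic acid
Conditions: NaClO2, NaH2PO4, 2-methyl-2-butene, t-BuOH/H2O, rt
Reagents that add atoms: sodium chlorite, [Na+].[O-]Cl=O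
Why: Pinnick oxidation converts the aryl aldehyde into the acid at buffered pH, which the MOM ether tolerates, with the alkene scavenger removing hypochlorite.

**Step 7**
Reactants: 13 2,4,6-trihydroxybenzaldehyde
Product: 14 2-hydroxy-4,6-bis(methoxymethoxy)benzaldehyde
Conditions: MOMCl (2.1 equiv.), i-Pr2NEt, CH2Cl2, 0 °C
Reagents that add atoms: chloromethyl methyl ether (MOMCl), COCCl
Why: Selective Williamson-type etherification: the substrate is symmetric, and after the first ortho hydroxyl and the para hydroxyl have reacted, the remaining hydroxyl is locked in a hydrogen bond to the formyl group and should stay free with limited reagent.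

**Step 8**
Reactants: 14 2-hydroxy-4,6-bis(methoxymethoxy)benzaldehyde
Product: 15 2-hydroxy-3-iodo-4,6-bis(methoxymethoxy)benzaldehyde
Conditions: NIS, DMF, 0 °C → rt, dark
Reagents that add atoms: N-iodosuccinimide, O=C1CCC(=O)N1I
Why: Electrophilic aromatic iodination of the highly activated ring is expected ortho to the free, hydrogen-bonded hydroxyl (the usual preference in 2-hydroxy-4,6-dialkoxyaryl carbonyl compounds), which places iodine at the future C8 between O1 and O7.

**Step 9**
Reactants: 15 2-hydroxy-3-iodo-4,6-bis(methoxymethoxy)benzaldehyde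
Product: 16 2-(hydroxymethyl)-6-iodo-3,5-bis(methoxymethoxy)phenol
Conditions: NaBH4, THF/MeOH, 0 °C
Reagents that add atoms: none
Why: Borohydride reduction takes the formyl group to the alcohol level, because a free aldehyde would be methylenated before the ester in step 13; the aryl iodide and MOM ethers are inert.

**Step 10**
Reactants: 16 2-(hydroxymethyl)-6-iodo-3,5-bis(methoxymethoxy)phenol
Product: 17 2-{[(tert-butyldimethylsilyl)oxy]methyl}-6-iodo-3,5-bis(methoxymethoxy)phenol
Conditions: TBSCl (1.05 equiv.), imidazole, CH2Cl2, 0 °C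
Reagents that add atoms: tert-butyldimethylsilyl chloride, CC(C)(C)[Si](C)(C)Cl
Why: Silylation should select the primary benzylic hydroxyl over the phenol, which is flanked by iodine and the CH2O group and hydrogen-bonded.

**Step 11**
Reactants: 17 2-{[(tert-butyldimethylsilyl)oxy]methyl}-6-iodo-3,5-bis(methoxymethoxy)phenol; 12 2-methoxy-4-(methoxymethoxy)benzoic acid
Product: 18 2-{[(tert-butyldimethylsilyl)oxy]methyl}-6-iodo-3,5-bis(methoxymethoxy)phenyl 2-methoxy-4-(methoxymethoxy)benzoate
Conditions: DCC, DMAP, CH2Cl2, rt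
Reagents that add atoms: none
Why: Steglich esterification through the acylpyridinium acylates hindered phenols under neutral conditions that spare MOM and TBS, and the silyl ether blocks acyl migration to the benzylic oxygen.

**Step 12**
Reactants: 9 (S)-lavandulyl iodide; 18 2-{[(tert-butyldimethylsilyl)oxy]methyl}-6-iodo-3,5-bis(methoxymethoxy)phenyl 2-methoxy-4-(methoxymethoxy)benzoate
Product: 20 2-{[(tert-butyldimethylsilyl)oxy]methyl}-3,5-bis(methoxymethoxy)-6-[(2R)-lavandulyl]phenyl 2-methoxy-4-(methoxymethoxy)benzoate, via lavandulylzinc iodide 19 (not isolated)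
Conditions: Zn dust (activated with BrCH2CH2Br and Me3SiCl), LiCl, THF, 35 °C; then 18, Pd(OAc)2 (5 mol%), SPhos (10 mol%), THF, rt → 45 °C
Reagents that add atoms: none
Why: Negishi sp3–sp2 coupling: zinc insertion into the primary iodide, oxidative addition of the aryl iodide to zerovalent palladium, transmetalation and reductive elimination form the C8–CH2 bond in the presence of the aryl ester, and the β-stereocentre is not involved.

**Step 13**
Reactants: 20 2-{[(tert-butyldimethylsilyl)oxy]methyl}-3,5-bis(methoxymethoxy)-6-[(2R)-lavandulyl]phenyl 2-methoxy-4-(methoxymethoxy)benzoate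
Product: 21 tert-butyl{[2-({1-[2-methoxy-4-(methoxymethoxy)phenyl]vinyl}oxy)-4,6-bis(methoxymethoxy)-3-[(2R)-lavandulyl]benzyl]oxy}dimethylsilane
Conditions: Cp2Ti(μ-CH2)(μ-Cl)AlMe2 (Tebbe reagent), pyridine, THF/toluene, −40 °C → rt; aq. NaOH quench; chromatography on Et3N-deactivated silica
Reagents that add atoms: Tebbe reagent Cp2Ti(μ-CH2)(μ-Cl)AlMe2 (bridging chloride drawn on titanium), C[Al](C)C[Ti](Cl)(C1C=CC=C1)C1C=CC=C1
Why: Tebbe methylenation of an aryl benzoate to the aryl 1-arylvinyl ether is a classical use of the titanium methylidene; the ester is the only carbonyl present, and the silyl ether, MOM ethers and the side-chain alkenes are not consumed.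

**Step 14**
Reactants: 21 tert-butyl{[2-({1-[2-methoxy-4-(methoxymethoxy)phenyl]vinyl}oxy)-4,6-bis(methoxymethoxy)-3-[(2R)-lavandulyl]benzyl]oxy}dimethylsilane
Product: 22 [2-({1-[2-methoxy-4-(methoxymethoxy)phenyl]vinyl}oxy)-4,6-bis(methoxymethoxy)-3-[(2R)-lavandulyl]phenyl]methanol
Conditions: Bu4NF, THF, 0 °C; filtration through basic alumina; used at once
Reagents that add atoms: none
Why: Fluoride desilylation is basic, so the acid-labile enol ether and the MOM ethers survive, and no ester remains that could migrate.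

**Step 15**
Reactants: 22 [2-({1-[2-methoxy-4-(methoxymethoxy)phenyl]vinyl}oxy)-4,6-bis(methoxymethoxy)-3-[(2R)-lavandulyl]phenyl]methanol
Product: 23 2-({1-[2-methoxy-4-(methoxymethoxy)phenyl]vinyl}oxy)-4,6-bis(methoxymethoxy)-3-[(2R)-lavandulyl]benzaldehyde
Conditions: MnO2 (excess), CH2Cl2, rt
Reagents that add atoms: none
Why: Manganese dioxide oxidation of the electron-rich benzylic alcohol is neutral and selective and stops at the aldehyde without touching the enol ether or the alkenes.

**Step 16**
Reactants: 23 2-({1-[2-methoxy-4-(methoxymethoxy)phenyl]vinyl}oxy)-4,6-bis(methoxymethoxy)-3-[(2R)-lavandulyl]benzaldehyde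
Product: 24 (2S)-2-[2-methoxy-4-(methoxymethoxy)phenyl]-5,7-bis(methoxymethoxy)-8-[(2R)-lavandulyl]chroman-4-one
Conditions: [Rh(cod)Cl]2 (2.5 mol%), DTBM-SEGPHOS (5.5 mol%, whichever enantiomer leads to the 2S chromanone), Na[B(3,5-(CF3)2C6H3)4] (5 mol%), 1,4-dioxane, 60 °C, rigorously dry and acid-free
Reagents that add atoms: none
Why: Proposed new method: oxidative addition of the C4 formyl C–H bond to the cationic monovalent rhodium–bisphosphine should give an acyl hydride of trivalent rhodium that binds the C2=C3 alkene of the 1-arylvinyl ether, inserts it with hydride going to C2 and rhodium to the terminal C3, and reductively eliminates to form the C3–C4 bond. The closest known reaction type is the rhodium-catalysed enantioselective endo hydroacylation of ortho-allylbenzaldehydes bearing 1,1-disubstituted alkenes to 3-substituted tetralones; this substrate is its oxygen-for-CH2 analogue, with an enol ether in place of the allyl alkene, which is why the label applies. Ring C closes in a 6-endo-trig sense through a seven-membered acyl rhodacycle. The C2 stereocentre is created in the hydride-insertion step under control of the chiral bisphosphine, the lavandulyl centre being too remote to interfere. The step needs endo over exo regioselectivity and chemoselectivity over the two side-chain alkenes and over decarbonylation. The substrate secures these because the exo path would pass through a tertiary benzylic alkyl rhodium and form a quaternary centre, the vinyl ether has no allylic hydrogen and cannot isomerise, the lavandulyl alkenes sit meta to the formyl group and cannot reach the acyl rhodium, and the C5 methoxymethoxy oxygen ortho to the formyl group can stabilise the acyl hydride by chelation.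

**Step 17**
Reactants: 24 (2S)-2-[2-methoxy-4-(methoxymethoxy)phenyl]-5,7-bis(methoxymethoxy)-8-[(2R)-lavandulyl]chroman-4-one
Product: 25 leachianone A
Conditions: 3 M aq. HCl, MeOH, 40 °C, stopped as soon as the last MOM ether is gone
Reagents that add atoms: none
Why: Acid-catalysed acetal exchange with methanol removes the three phenolic MOM ethers (the chelated C5 one first) under conditions mild enough that hydration or cyclisation of the side-chain alkenes and ring-opening at C2 should not compete.

**Compound list**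
1 | (S)-4-benzyloxazolidin-2-one | O=C1OC[C@H](Cc2ccccc2)N1 | starting material
2 | 3-methylbut-2-enoyl chloride | CC(C)=CC(=O)Cl | starting material
3 | lithium (S)-4-benzyl-2-oxooxazolidin-3-ide | [Li+].O=C1OC[C@H](Cc2ccccc2)[N-]1 | intermediate
4 | (S)-4-benzyl-3-(3-methylbut-2-enoyl)oxazolidin-2-one | CC(C)=CC(=O)N1[C@@H](Cc2ccccc2)COC1=O | intermediate
5 | prenyl bromide (1-bromo-3-methylbut-2-ene) | CC(C)=CCBr | starting material
6 | sodium Z(O)-dienolate of 4 | [Na+].C=C(C)/C=C(\[O-])N1[C@@H](Cc2ccccc2)COC1=O | intermediate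
7 | (S)-4-benzyl-3-[(2S)-5-methyl-2-(prop-1-en-2-yl)hex-4-enoyl]oxazolidin-2-one | C=C(C)[C@H](CC=C(C)C)C(=O)N1[C@@H](Cc2ccccc2)COC1=O | intermediate
8 | (S)-lavandulol, (2S)-5-methyl-2-(prop-1-en-2-yl)hex-4-en-1-ol | C=C(C)[C@H](CC=C(C)C)CO | intermediate
9 | (S)-lavandulyl iodide, (2S)-1-iodo-5-methyl-2-(prop-1-en-2-yl)hex-4-ene | C=C(C)[C@H](CC=C(C)C)CI | intermediate
10 | 4-hydroxy-2-methoxybenzaldehyde | COc1cc(O)ccc1C=O | starting material
11 | 2-methoxy-4-(methoxymethoxy)benzaldehyde | COCOc1ccc(C=O)c(OC)c1 | intermediate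
12 | 2-methoxy-4-(methoxymethoxy)benzoic acid | COCOc1ccc(C(=O)O)c(OC)c1 | intermediate
13 | 2,4,6-trihydroxybenzaldehyde | O=Cc1c(O)cc(O)cc1O | starting material
14 | 2-hydroxy-4,6-bis(methoxymethoxy)benzaldehyde | COCOc1cc(O)c(C=O)c(OCOC)c1 | intermediate
15 | 2-hydroxy-3-iodo-4,6-bis(methoxymethoxy)benzaldehyde | COCOc1cc(OCOC)c(C=O)c(O)c1I | intermediate
16 | 2-(hydroxymethyl)-6-iodo-3,5-bis(methoxymethoxy)phenol | COCOc1cc(OCOC)c(CO)c(O)c1I | intermediate
17 | 2-{[(tert-butyldimethylsilyl)oxy]methyl}-6-iodo-3,5-bis(methoxymethoxy)phenol | COCOc1cc(OCOC)c(CO[Si](C)(C)C(C)(C)C)c(O)c1I | intermediate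
18 | 2-{[(tert-butyldimethylsilyl)oxy]methyl}-6-iodo-3,5-bis(methoxymethoxy)phenyl 2-methoxy-4-(methoxymethoxy)benzoate | COCOc1ccc(C(=O)Oc2c(I)c(OCOC)cc(OCOC)c2CO[Si](C)(C)C(C)(C)C)c(OC)c1 | intermediate
19 | [(2S)-5-methyl-2-(prop-1-en-2-yl)hex-4-en-1-yl]zinc iodide | C=C(C)[C@H](CC=C(C)C)C[Zn]I | intermediate
20 | 2-{[(tert-butyldimethylsilyl)oxy]methyl}-3,5-bis(methoxymethoxy)-6-[(2R)-5-methyl-2-(prop-1-en-2-yl)hex-4-en-1-yl]phenyl 2-methoxy-4-(methoxymethoxy)benzoate | C=C(C)[C@H](CC=C(C)C)Cc1c(OCOC)cc(OCOC)c(CO[Si](C)(C)C(C)(C)C)c1OC(=O)c1ccc(OCOC)cc1OC | intermediate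
21 | tert-butyl{[2-({1-[2-methoxy-4-(methoxymethoxy)phenyl]vinyl}oxy)-4,6-bis(methoxymethoxy)-3-[(2R)-5-methyl-2-(prop-1-en-2-yl)hex-4-en-1-yl]benzyl]oxy}dimethylsilane | C=C(C)[C@H](CC=C(C)C)Cc1c(OCOC)cc(OCOC)c(CO[Si](C)(C)C(C)(C)C)c1OC(=C)c1ccc(OCOC)cc1OC | intermediate
22 | [2-({1-[2-methoxy-4-(methoxymethoxy)phenyl]vinyl}oxy)-4,6-bis(methoxymethoxy)-3-[(2R)-5-methyl-2-(prop-1-en-2-yl)hex-4-en-1-yl]phenyl]methanol | C=C(C)[C@H](CC=C(C)C)Cc1c(OCOC)cc(OCOC)c(CO)c1OC(=C)c1ccc(OCOC)cc1OC | intermediate
23 | 2-({1-[2-methoxy-4-(methoxymethoxy)phenyl]vinyl}oxy)-4,6-bis(methoxymethoxy)-3-[(2R)-5-methyl-2-(prop-1-en-2-yl)hex-4-en-1-yl]benzaldehyde | C=C(C)[C@H](CC=C(C)C)Cc1c(OCOC)cc(OCOC)c(C=O)c1OC(=C)c1ccc(OCOC)cc1OC | intermediate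
24 | (2S)-2-[2-methoxy-4-(methoxymethoxy)phenyl]-5,7-bis(methoxymethoxy)-8-[(2R)-5-methyl-2-(prop-1-en-2-yl)hex-4-en-1-yl]chroman-4-one | C=C(C)[C@H](CC=C(C)C)Cc1c(OCOC)cc(OCOC)c2c1O[C@H](c1ccc(OCOC)cc1OC)CC2=O | intermediate
25 | leachianone A, (2S)-5,7-dihydroxy-2-(4-hydroxy-2-methoxyphenyl)-8-[(2R)-5-methyl-2-(prop-1-en-2-yl)hex-4-en-1-yl]chroman-4-one | C=C(C)[C@H](CC=C(C)C)Cc1c(O)cc(O)c2c1O[C@H](c1ccc(O)cc1OC)CC2=O | target

**Step count and risks**
Total step count: 17. Longest linear sequence: 11 steps (steps 7–17, from 13).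

Steps most likely to fail:

1. Step 16. Decarbonylation of the acyl rhodium hydride may outrun insertion of the hindered, electron-rich enol ether; adventitious acid may hydrolyse the enol ether; or facial discrimination in the hydride insertion may be poor. The fallback uses known chemistry, sets out from 23 and returns at 24.
   - Mild hydrolysis of the enol ether of 23 (PPTS, acetone/H2O, rt) frees the salicylaldehyde 2-hydroxy-4,6-bis(methoxymethoxy)-3-[(2R)-lavandulyl]benzaldehyde F1.
   - Excess MeMgBr (THF, 0 °C) gives the 1-arylethanol F2, as carbinol epimers of no consequence.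
   - MnO2 (CH2Cl2) gives the 2'-hydroxyacetophenone F3.
   - Claisen–Schmidt condensation with aldehyde 11 (KOH, EtOH, rt) gives the 2'-hydroxychalcone F4.
   - Intramolecular oxa-Michael closure (NaOAc, EtOH, reflux) should give 24 together with its (2R) epimer F5. The two are separated by preparative HPLC on a chiral stationary phase, and F5 is returned to the chalcone–flavanone equilibrium with base.

2. Step 12. Oxidative addition and transmetalation at the doubly ortho-oxygenated aryl iodide may be slow, so that protodezincation or β-hydride elimination of the alkyl palladium takes over; radical scrambling during zinc insertion is a lesser concern. The fallback sets out from 9 and 18 and returns at 20.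
   - Iodine–lithium exchange on 9 (t-BuLi, Et2O, −78 °C) and trapping with 9-methoxy-9-borabicyclo[3.3.1]nonane gives the lithium B-lavandulyl-B-methoxy-9-borabicyclo[3.3.1]nonane ate complex F6.
   - B-alkyl Suzuki–Miyaura coupling of this with 18 (Pd(dppf)Cl2, AsPh3, K3PO4, DMF/THF, rt) should give 20 by a polar, room-temperature transmetalation from boron.

3. Step 13. Methylenation of the hindered, electron-rich aryl ester may be incomplete, or the very acid-labile enol ether may be lost during isolation. The fallback forms the O1–C2 bond instead of the C2=C3 bond; it sets out from 20 and 11 and returns at 21.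
   - Methanolysis of 20 (K2CO3, MeOH, rt) gives the phenol 2-{[(tert-butyldimethylsilyl)oxy]methyl}-3,5-bis(methoxymethoxy)-6-[(2R)-lavandulyl]phenol F7.
   - Aldehyde 11 with MeMgBr (THF, 0 °C) gives 1-[2-methoxy-4-(methoxymethoxy)phenyl]ethanol F8.
   - MnO2 gives 1-[2-methoxy-4-(methoxymethoxy)phenyl]ethanone F9.
   - KN(SiMe3)2 and PhNTf2 (THF, −78 °C) give 1-[2-methoxy-4-(methoxymethoxy)phenyl]vinyl trifluoromethanesulfonate F10.
   - Palladium-catalysed C–O coupling of F7 with F10 (Pd2(dba)3, 2-(di-tert-butylphosphino)biphenyl, NaOt-Bu, toluene, 80 °C) should give 21.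

**Further compounds**
F1 | step 16 | 2-hydroxy-4,6-bis(methoxymethoxy)-3-[(2R)-5-methyl-2-(prop-1-en-2-yl)hex-4-en-1-yl]benzaldehyde | C=C(C)[C@H](CC=C(C)C)Cc1c(OCOC)cc(OCOC)c(C=O)c1O
F2 | step 16 | 1-{2-hydroxy-4,6-bis(methoxymethoxy)-3-[(2R)-5-methyl-2-(prop-1-en-2-yl)hex-4-en-1-yl]phenyl}ethanol (carbinol epimers) | C=C(C)[C@H](CC=C(C)C)Cc1c(OCOC)cc(OCOC)c(C(C)O)c1O
F3 | step 16 | 1-{2-hydroxy-4,6-bis(methoxymethoxy)-3-[(2R)-5-methyl-2-(prop-1-en-2-yl)hex-4-en-1-yl]phenyl}ethanone | C=C(C)[C@H](CC=C(C)C)Cc1c(OCOC)cc(OCOC)c(C(C)=O)c1O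
F4 | step 16 | (E)-1-{2-hydroxy-4,6-bis(methoxymethoxy)-3-[(2R)-5-methyl-2-(prop-1-en-2-yl)hex-4-en-1-yl]phenyl}-3-[2-methoxy-4-(methoxymethoxy)phenyl]prop-2-en-1-one | C=C(C)[C@H](CC=C(C)C)Cc1c(OCOC)cc(OCOC)c(C(=O)/C=C/c2ccc(OCOC)cc2OC)c1O
F5 | step 16 | (2R)-2-[2-methoxy-4-(methoxymethoxy)phenyl]-5,7-bis(methoxymethoxy)-8-[(2R)-5-methyl-2-(prop-1-en-2-yl)hex-4-en-1-yl]chroman-4-one | C=C(C)[C@H](CC=C(C)C)Cc1c(OCOC)cc(OCOC)c2c1O[C@@H](c1ccc(OCOC)cc1OC)CC2=O
F6 | step 12 | lithium 9-methoxy-9-[(2S)-5-methyl-2-(prop-1-en-2-yl)hex-4-en-1-yl]-9-boranuidabicyclo[3.3.1]nonane | [Li+].C=C(C)[C@H](CC=C(C)C)C[B-]1(OC)C2CCCC1CCC2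
F7 | step 13 | 2-{[(tert-butyldimethylsilyl)oxy]methyl}-3,5-bis(methoxymethoxy)-6-[(2R)-5-methyl-2-(prop-1-en-2-yl)hex-4-en-1-yl]phenol | C=C(C)[C@H](CC=C(C)C)Cc1c(OCOC)cc(OCOC)c(CO[Si](C)(C)C(C)(C)C)c1O
F8 | step 13 | 1-[2-methoxy-4-(methoxymethoxy)phenyl]ethanol | COCOc1ccc(C(C)O)c(OC)c1
F9 | step 13 | 1-[2-methoxy-4-(methoxymethoxy)phenyl]ethanone | COCOc1ccc(C(C)=O)c(OC)c1
F10 | step 13 | 1-[2-methoxy-4-(methoxymethoxy)phenyl]vinyl trifluoromethanesulfonate | COCOc1ccc(C(=C)OS(=O)(=O)C(F)(F)F)c(OC)c1
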